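**Plan**

1. Retrosynthesis (gibberellane numbering, α = lactone face): unmask the C7 acid, 11-OH and C16=C17; cut C2–O and C3–O (osmylation of a Δ2 alkene); cut the lactone bond C4–C19 together with H-2 (hemioxalate on O10); then cut C3=C4 (metathesis), C9–C10 (aldol), C5–C6 ([3,3] shift), C8–C15 (radical), C8–C6 and C13–C16.
2. Forward: ring C (cyclohexenone) → ring D (bicyclo[3.2.1]octanone) → side chain → ring B → ring A → γ-lactone → diol.
3. Enabling feature: in the trans-fused rings A/B the tertiary O10 is axial on the α face of the cyclohexene ring A and 1,3 to C4, so a one-carbon radical hanging from O10 closes the five-membered lactone on C4. C4 carries no hydrogen, so the C3 radical can only lose H-2, which gives the Δ2 alkene of a bicyclo[3.2.1] lactone with an open β face.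
4. Stereochemistry: C13 by rhodium/(R)-BINAP conjugate addition; C8 relayed from C13 by the bridging cyclisation; C6 in the Claisen step; C5, C9 and C10 in the aldol; C11 by hydroxyl-directed reduction; C4 by the tether; C2 and C3 by exo-face osmylation.
5. Helpers: a tert-butyl ester on C7, and one iodo ether that masks both 11-OH and the C16 methylidene; both are removed in the last two steps.

Key step: step 16

Remark: (E)-3-iodo-2-methylprop-2-en-1-ol (1) is taken as a purchasable building block; compounds 4, 11 and 15–17 are carried as mixtures at centres that are erased or corrected later, as stated at each compound.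

**Step 1**
Reactants: 1 (E)-3-iodo-2-methylprop-2-en-1-ol
Product: 2 (E)-3-iodo-2-methylprop-2-en-1-yl acetate
Conditions: Ac2O, pyridine, DMAP (cat.), CH2Cl2, 0 → 25 °C
Reagents that add atoms: acetic anhydride, CC(=O)OC(C)=O
Why: DMAP-catalysed acetylation (nucleophilic acyl substitution) installs the two carbons that become C6 and C7; no stereocentre is involved.

**Step 2**
Reactants: 2 (E)-3-iodo-2-methylprop-2-en-1-yl acetate; 3 pent-4-enal
Product: 4 (E)-4-hydroxy-2-methylocta-2,7-dien-1-yl acetate (racemic)
Conditions: CrCl2 (4 equiv), NiCl2 (1 mol %), DMF, 25 °C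
Reagents that add atoms: none
Why: Nozaki–Hiyama–Kishi coupling adds the alkenyl iodide to the aldehyde with retention of the E geometry and tolerates the acetate; the new carbinol centre is racemic and becomes a ketone in step 7.

**Step 3**
Reactants: 5 cyclohex-2-en-1-one; 6 isopropenylboronic acid pinacol ester
Product: 7 (R)-3-(prop-1-en-2-yl)cyclohexan-1-one
Conditions: [Rh(cod)Cl]2 (1.5 mol %), (R)-BINAP (3.3 mol %), KOH (10 mol %), dioxane/H2O 10:1, 50 °C
Reagents that add atoms: none
Why: Hayashi–Miyaura rhodium-catalysed asymmetric 1,4-addition of an alkenylboron reagent; the (R)-BINAP complex selects the enone face and sets the future C13 (R in 7).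

**Step 4**
Reactants: 7 (R)-3-(prop-1-en-2-yl)cyclohexan-1-one
Product: 9 (R)-5-(prop-1-en-2-yl)cyclohex-2-en-1-one, via silyl enol ether 8 (not isolated)
Conditions: LiN(iPr)2 (commercial solution), Me3SiCl, THF, −78 °C; then Pd(OAc)2 (10 mol %), O2 (1 atm), DMSO, 25 °C
Reagents that add atoms: none
Why: Kinetic deprotonation on the side remote from the C3 substituent followed by Saegusa–Ito dehydrogenation (aerobic catalytic variant) should give the 5-substituted enone; the stereocentre is not touched.

**Step 5**
Reactants: 9 (R)-5-(prop-1-en-2-yl)cyclohex-2-en-1-one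
Product: 10 (R)-5-(3-chloroprop-1-en-2-yl)cyclohex-2-en-1-one
Conditions: Ca(OCl)2, solid CO2, CH2Cl2/H2O, 0 °C
Reagents that add atoms: calcium hypochlorite, [Ca+2].[O-]Cl.[O-]Cl
Why: Ene-type allylic chlorination by hypochlorous acid attacks only the electron-rich 1,1-disubstituted alkene and leaves the enone alkene, as in the known conversion of carvone into 10-chlorocarvone.

**Step 6**
Reactants: 4 (E)-4-hydroxy-2-methylocta-2,7-dien-1-yl acetate; 10 (R)-5-(3-chloroprop-1-en-2-yl)cyclohex-2-en-1-one
Product: 11 (E)-4-hydroxy-2-methylocta-2,7-dien-1-yl 2-[(5R)-5-(3-chloroprop-1-en-2-yl)-1-hydroxycyclohex-2-en-1-yl]acetate (mixture at both carbinol carbons)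
Conditions: 4, LiN(iPr)2 (2.2 equiv), THF, −78 °C; then 10, −78 °C; AcOH quench at −78 °C
Reagents that add atoms: none
Why: Kinetic 1,2-addition of the lithium ester enolate (aldol-type) to the enone carbonyl forms the C8–C6 bond, with the alkoxide of 4 as a spectator; both carbinol centres are removed in step 7.

**Step 7**
Reactants: 11 (E)-4-hydroxy-2-methylocta-2,7-dien-1-yl 2-[(5R)-5-(3-chloroprop-1-en-2-yl)-1-hydroxycyclohex-2-en-1-yl]acetate
Product: 12 (E)-2-methyl-4-oxoocta-2,7-dien-1-yl 2-[(5S)-5-(3-chloroprop-1-en-2-yl)-3-oxocyclohex-1-en-1-yl]acetate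
Conditions: pyridinium chlorochromate (C5H5NH)[CrO3Cl] (5 equiv), 4 Å molecular sieves, CH2Cl2, 25 °C
Reagents that add atoms: pyridinium chlorochromate, c1cc[nH+]cc1.[O-][Cr](=O)(=O)Cl
Why: Dauben oxidative transposition ([3,3] shift of the tertiary allylic chromate ester) moves the oxygen to C11 and makes C8 the β-carbon of the enone, while the secondary allylic alcohol is oxidised to the chain enone in the same operation; no stereocentre is formed.

**Step 8**
Reactants: 12 (E)-2-methyl-4-oxoocta-2,7-dien-1-yl 2-[(5S)-5-(3-chloroprop-1-en-2-yl)-3-oxocyclohex-1-en-1-yl]acetate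
Product: 13 (E)-2-methyl-4-oxoocta-2,7-dien-1-yl 2-[(1R,5S)-6-methylidene-3-oxobicyclo[3.2.1]octan-1-yl]acetate
Conditions: Bu3SnH (syringe pump), AIBN (cat.), benzene, 80 °C, high dilution
Reagents that add atoms: none
Why: 5-exo-trig radical cyclisation (intramolecular Giese addition) of the nucleophilic allyl radical onto the enone β-carbon closes ring D; the two-carbon bridge can only span C13 and C8 on one face, so the quaternary C8 is relayed from C13, and the symmetric allyl radical gives the exocyclic methylidene from either terminus.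

**Step 9**
Reactants: 13 (E)-2-methyl-4-oxoocta-2,7-dien-1-yl 2-[(1R,5S)-6-methylidene-3-oxobicyclo[3.2.1]octan-1-yl]acetate
Product: 16 (2S)-2-[(1R,5S)-6-methylidene-3-oxobicyclo[3.2.1]octan-1-yl]-4-oxo-3-(prop-1-en-2-yl)oct-7-enoic acid (mixture at chain C3 = gibberellane C5), via tris-silyl ketene acetal 14 (not isolated), via rearranged silyl ester 15 (not isolated)
Conditions: LiN(iPr)2 (3.5 equiv, commercial solution), Me3SiCl (6 equiv), THF, −78 → 45 °C; then 1 M HCl
Reagents that add atoms: none
Why: Ireland–Claisen rearrangement (chair [3,3] shift of the silyl ketene acetal, both ketones protected in situ as silyl enol ethers) forms C5–C6 and the isopropenyl group; C6 should be set by attack on the ketene acetal face turned away from the C9 arm that carries the bulky silyl enol ether, and C5 is left as a mixture that is corrected in step 11.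

**Step 10**
Reactants: 16 (2S)-2-[(1R,5S)-6-methylidene-3-oxobicyclo[3.2.1]octan-1-yl]-4-oxo-3-(prop-1-en-2-yl)oct-7-enoic acid
Product: 17 tert-butyl (2S)-2-[(1R,5S)-6-methylidene-3-oxobicyclo[3.2.1]octan-1-yl]-4-oxo-3-(prop-1-en-2-yl)oct-7-enoate (mixture at chain C3)
Conditions: Me2NCH(OtBu)2, toluene, 80 °C
Reagents that add atoms: N,N-dimethylformamide di-tert-butyl acetal, CN(C)C(OC(C)(C)C)OC(C)(C)C
Why: O-alkylation of the carboxylate by the amide acetal gives the tert-butyl ester without acyl activation, so the γ-keto acid cannot close to an enol lactone; no stereocentre is touched.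

**Step 11**
Reactants: 17 tert-butyl (2S)-2-[(1R,5S)-6-methylidene-3-oxobicyclo[3.2.1]octan-1-yl]-4-oxo-3-(prop-1-en-2-yl)oct-7-enoate
Product: 18 tricyclic ketol (rings B/C/D): 5α-isopropenyl, 6β-CO2tBu, 9β-H, 10α-OH, 10β-but-3-enyl, 11-oxo, 16-methylidene
Conditions: KOtBu (1.1 equiv), THF, −40 °C; AcOH quench at −40 °C
Reagents that add atoms: none
Why: Intramolecular aldol addition (5-enolexo-exo-trig) of the C9 enolate of the C11 ketone to the C10 ketone closes ring B: attack from the exo face of the bicyclooctanone (away from the C15–C16 bridge) sets C9, the potassium chelate between the two oxygens puts O10 cis to C11, and C5 equilibrates through the C10 enolate before closure so that the isopropenyl group ends trans to both the ester and the butenyl chain.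

**Step 12**
Reactants: 18 tricyclic ketol
Product: 19 tricyclic 10α,11β-diol (5α-isopropenyl, 6β-CO2tBu, 10β-but-3-enyl, 16-methylidene)
Conditions: Me4NBH(OAc)3, MeCN/AcOH 1:1, −20 °C
Reagents that add atoms: none
Why: Evans–Saksena hydroxyl-directed reduction: hydride is delivered intramolecularly from the C10 alkoxyborohydride to the exo face of the C11 ketone, which is also the less hindered face, giving the endo (11β) alcohol.

**Step 13**
Reactants: 19 tricyclic 10α,11β-diol
Product: 20 tetracyclic diene diol (ring A closed, C3=C4, 5β-H, 10α-OH, 11β-OH, 6β-CO2tBu, 16-methylidene)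
Conditions: second-generation Grubbs catalyst RuCl2(H2IMes)(PCy3)(=CHPh) (5 mol %), CH2Cl2, 40 °C
Reagents that add atoms: none
Why: Ring-closing metathesis between the butenyl and isopropenyl groups forms the trisubstituted C3=C4 alkene of ring A; the trans ring fusion follows from the trans arrangement of the two arms, and the hindered exocyclic methylidene has no partner within reach.

**Step 14**
Reactants: 20 tetracyclic diene diol
Product: 21 iodo ether (11β,16-epoxy-17-iodo; C3=C4; free 10α-OH; 6β-CO2tBu)
Conditions: I2, NaHCO3, MeCN, 0 °C, dark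
Reagents that add atoms: iodine, II
Why: Iodoetherification (5-exo, Markovnikov): the endo 11β-hydroxyl lies over C16 and captures the iodonium ion of the exocyclic alkene, which masks 11-OH and C16=C17 in one operation and fixes C16 by the bridge; the C3=C4 alkene is not consumed because O10 could reach its substituted carbon only through an oxetane and C3 only through a boat.

**Step 15**
Reactants: 21 iodo ether
Product: 23 hemioxalate (10α-O-CO-CO2H) of iodo ether 21, via chlorooxalate 22 (not isolated)
Conditions: (COCl)2, 2,6-lutidine, CH2Cl2, 0 °C; then H2O, THF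
Reagents that add atoms: oxalyl chloride, ClC(=O)C(=O)Cl; water, O
Why: Acylation of the tertiary alcohol by oxalyl chloride and hydrolysis of the remaining acid chloride gives the alkyl hydrogen oxalate, the usual precursor of alkoxycarbonyl radicals from hindered alcohols; this step brings in C19.

**Step 16**
Reactants: 23 hemioxalate of iodo ether 21
Product: 25 Δ2-lactone (19,10-lactone with C2=C3; 4β-methyl; 11β,16-epoxy-17-iodo; 6β-CO2tBu), via collidinium oxalate 24 (not isolated)
Conditions: 2,4,6-collidine (1 equiv), Cu(OAc)2 (20 mol %), n-Bu4NBF4 (0.1 M), MeCN, graphite felt anode, Pt cathode (catholyte AcOH/n-Bu4NBF4/MeCN), divided cell, constant current, 25 °C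
Reagents that add atoms: none
Why: Proposed new method: the carboxylate of 24 is oxidised at the anode and loses CO2 to give the alkoxycarbonyl radical on O10, which adds 5-exo-trig to C4 of the C3=C4 alkene; the secondary C3 radical is captured by Cu(OAc)2 as a trivalent alkylcopper species that undergoes β-hydride elimination of H-2, and the monovalent copper is reoxidised at the anode while protons are reduced at the cathode. The closest known chemistry is the oxidative generation of alkoxycarbonyl radicals from alkyl hemioxalates with 5-exo cyclisation onto homoallylic alkenes to give γ-lactones, combined with the Kochi copper-mediated oxidative elimination of alkyl radicals in Kolbe-type decarboxylations; running the two together under anodic conditions is the untested part. The γ-lactone ring (C19–O–C10–C5–C4) closes in the 5-exo-trig radical mode. The new quaternary centre C4 is controlled by the tether: the carbonyl radical hangs from the axial α-oxygen on C10 and can reach only the α lobe of C4, so C19 is α and the methyl group β. The step needs attack at C4 and not at C3 (1,4-bridging to a bicyclo[2.2.2] lactone) and cyclisation faster than loss of the second CO2; the trans ring fusion holds ring A in a half-chair in which O10 is 1,3-diaxial to C4 while C3 can be reached only through a boat, and the two-atom tether makes closure fast. The position of the new alkene is fixed because C4 has no hydrogen, so the elimination can only use C2–H.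

**Step 17**
Reactants: 25 Δ2-lactone
Product: 26 2β,3β-diol lactone (11β,16-epoxy-17-iodo; 6β-CO2tBu)
Conditions: OsO4 (5 mol %), N-methylmorpholine N-oxide, acetone/H2O 4:1, 25 °C
Reagents that add atoms: N-methylmorpholine N-oxide, C[N+]1([O-])CCOCC1; water, O
Why: Upjohn dihydroxylation adds both oxygens syn to the exo (β) face of the C1–C2–C3 bridge, away from the lactone bridge on the α face, which sets C2 and C3; C2=C3 is the only alkene present.

**Step 18**
Reactants: 26 2β,3β-diol lactone tert-butyl ester
Product: 27 2β,3β-diol lactone 7-carboxylic acid (11β,16-epoxy-17-iodo)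
Conditions: CF3CO2H, CH2Cl2, 0 → 25 °C
Reagents that add atoms: none
Why: Acidolysis of the tert-butyl ester (loss of 2-methylpropene) frees the C7 acid without base, so no retro-aldol epimerisation at C3 can occur; the acid-sensitive exocyclic alkene is still masked.

**Step 19**
Reactants: 27 2β,3β-diol lactone 7-carboxylic acid
Product: 28 CNP0322347.1 (2β,3β,11β-trihydroxy 19,10-lactone 7-acid with 16-methylidene)
Conditions: Zn dust (activated), AcOH/THF 1:3, 25 °C
Reagents that add atoms: none
Why: Zinc-mediated reductive β-elimination of the β-iodo ether (Boord-type) regenerates the C16=C17 methylidene and the 11β-hydroxyl under nearly neutral conditions; no other stereocentre is touched.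

**Compound list**

1 | (E)-3-iodo-2-methylprop-2-en-1-ol | OC/C(C)=C/I | starting material
2 | (E)-3-iodo-2-methylprop-2-en-1-yl acetate | CC(=O)OC/C(C)=C/I | intermediate
3 | pent-4-enal | C=CCCC=O | starting material
4 | (E)-4-hydroxy-2-methylocta-2,7-dien-1-yl acetate (racemic carbinol) | CC(=O)OC/C(C)=C/C(O)CCC=C | intermediate
5 | cyclohex-2-en-1-one | O=C1C=CCCC1 | starting material
6 | isopropenylboronic acid pinacol ester | CC(=C)B1OC(C)(C)C(C)(C)O1 | starting material
7 | (R)-3-(prop-1-en-2-yl)cyclohexan-1-one | CC(=C)[C@H]1CC(=O)CCC1 | intermediate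
8 | (R)-trimethyl{[5-(prop-1-en-2-yl)cyclohex-1-en-1-yl]oxy}silane | CC(=C)[C@H]1CC(O[Si](C)(C)C)=CCC1 | intermediate
9 | (R)-5-(prop-1-en-2-yl)cyclohex-2-en-1-one | CC(=C)[C@H]1CC(=O)C=CC1 | intermediate
10 | (R)-5-(3-chloroprop-1-en-2-yl)cyclohex-2-en-1-one | ClCC(=C)[C@H]1CC(=O)C=CC1 | intermediate
11 | (E)-4-hydroxy-2-methylocta-2,7-dien-1-yl 2-[(5R)-5-(3-chloroprop-1-en-2-yl)-1-hydroxycyclohex-2-en-1-yl]acetate (mixture at both carbinol carbons) | ClCC(=C)[C@H]1CC(O)(CC(=O)OC/C(C)=C/C(O)CCC=C)C=CC1 | intermediate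
12 | (E)-2-methyl-4-oxoocta-2,7-dien-1-yl 2-[(5S)-5-(3-chloroprop-1-en-2-yl)-3-oxocyclohex-1-en-1-yl]acetate | ClCC(=C)[C@H]1CC(CC(=O)OC/C(C)=C/C(=O)CCC=C)=CC(=O)C1 | intermediate
13 | (E)-2-methyl-4-oxoocta-2,7-dien-1-yl 2-[(1R,5S)-6-methylidene-3-oxobicyclo[3.2.1]octan-1-yl]acetate | C=C1C[C@]2(CC(=O)OC/C(C)=C/C(=O)CCC=C)C[C@H]1CC(=O)C2 | intermediate
14 | tris(trimethylsilyl) derivative of 13: ester silyl ketene acetal, C11 silyl enol ether and C10 silyl dienol ether | C=C1C[C@]2(C=C(O[Si](C)(C)C)OC/C(C)=C/C(O[Si](C)(C)C)=CCC=C)C[C@H]1C=C(O[Si](C)(C)C)C2 | intermediate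
15 | rearranged trimethylsilyl ester with both silyl enol ethers (mixture at gibberellane C5) | C=C1C[C@]2([C@@H](C(=O)O[Si](C)(C)C)C(C(C)=C)C(O[Si](C)(C)C)=CCC=C)C[C@H]1C=C(O[Si](C)(C)C)C2 | intermediate
16 | (2S)-2-[(1R,5S)-6-methylidene-3-oxobicyclo[3.2.1]octan-1-yl]-4-oxo-3-(prop-1-en-2-yl)oct-7-enoic acid (mixture at chain C3 = gibberellane C5) | C=C1C[C@]2([C@@H](C(=O)O)C(C(C)=C)C(=O)CCC=C)C[C@H]1CC(=O)C2 | intermediate
17 | tert-butyl ester of 16 (mixture at gibberellane C5) | C=C1C[C@]2([C@@H](C(=O)OC(C)(C)C)C(C(C)=C)C(=O)CCC=C)C[C@H]1CC(=O)C2 | intermediate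
18 | tricyclic ketol: 5α-isopropenyl, 6β-CO2tBu, 9β-H, 10α-OH, 10β-but-3-enyl, 11-oxo, 16-methylidene | C=C1C[C@]23C[C@H]1CC(=O)[C@H]2[C@](O)(CCC=C)[C@@H](C(C)=C)[C@@H]3C(=O)OC(C)(C)C | intermediate
19 | tricyclic 10α,11β-diol (otherwise as 18) | C=C1C[C@]23C[C@H]1C[C@H](O)[C@H]2[C@](O)(CCC=C)[C@@H](C(C)=C)[C@@H]3C(=O)OC(C)(C)C | intermediate
20 | tetracyclic diene diol: ring A with C3=C4, 5β-H, 10α-OH, 11β-OH, 6β-CO2tBu, 16-methylidene | C=C1C[C@]23C[C@H]1C[C@H](O)[C@H]2[C@]1(O)CCC=C(C)[C@H]1[C@@H]3C(=O)OC(C)(C)C | intermediate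
21 | iodo ether: 11β,16-epoxy-17-iodo, C3=C4, 10α-OH, 6β-CO2tBu | IC[C@]14C[C@]23C[C@H]1C[C@H](O4)[C@H]2[C@]5(O)CCC=C(C)[C@H]5[C@@H]3C(=O)OC(C)(C)C | intermediate
22 | 10α-chlorooxalate of 21 | IC[C@]14C[C@]23C[C@H]1C[C@H](O4)[C@H]2[C@]5(OC(=O)C(=O)Cl)CCC=C(C)[C@H]5[C@@H]3C(=O)OC(C)(C)C | intermediate
23 | 10α-hemioxalate (hydrogen oxalate) of 21 | IC[C@]14C[C@]23C[C@H]1C[C@H](O4)[C@H]2[C@]5(OC(=O)C(=O)O)CCC=C(C)[C@H]5[C@@H]3C(=O)OC(C)(C)C | intermediate
24 | 2,4,6-trimethylpyridinium salt of 23 | IC[C@]14C[C@]23C[C@H]1C[C@H](O4)[C@H]2[C@]5(OC(=O)C(=O)[O-])CCC=C(C)[C@H]5[C@@H]3C(=O)OC(C)(C)C.Cc1cc(C)[nH+]c(C)c1 | intermediate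
25 | Δ2-lactone: 19,10-lactone, C2=C3, 4β-methyl, 11β,16-epoxy-17-iodo, 6β-CO2tBu | IC[C@]14C[C@]23C[C@H]1C[C@H](O4)[C@H]2[C@@]56CC=C[C@@](C)(C(=O)O5)[C@H]6[C@@H]3C(=O)OC(C)(C)C | intermediate
26 | 2β,3β-diol of 25 | IC[C@]14C[C@]23C[C@H]1C[C@H](O4)[C@H]2[C@@]56C[C@H](O)[C@H](O)[C@@](C)(C(=O)O5)[C@H]6[C@@H]3C(=O)OC(C)(C)C | intermediate
27 | 7-carboxylic acid of 26 | IC[C@]14C[C@]23C[C@H]1C[C@H](O4)[C@H]2[C@@]56C[C@H](O)[C@H](O)[C@@](C)(C(=O)O5)[C@H]6[C@@H]3C(=O)O | intermediate
28 | CNP0322347.1: 2β,3β,11β-trihydroxy 19,10-lactone 7-acid with 16-methylidene | C=C1C[C@]23C[C@H]1C[C@H](O)[C@H]2[C@@]12C[C@H](O)[C@H](O)[C@@](C)(C(=O)O1)[C@H]2[C@@H]3C(=O)O | target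

**Step count and risks**

Total steps: 19. Longest linear sequence: 17 (steps 3 to 19); steps 1 and 2 make the side chain 4 that enters in step 6.

Steps most likely to fail:

Step 16 (Proposed new method). The alkoxycarbonyl radical may lose its second CO2 before it cyclises, may bridge to C3 in the six-membered mode, or the C3 radical may be over-oxidised to a cation and rearrange. The fallback forms the same bond by intramolecular enolate acylation and sets out from 21:
- KN(SiMe3)2 and methyl chloroformate should give the 10α-methyl carbonate F1.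
- Hydroboration and oxidation (BH3·THF; NaBO3) should give the 3-hydroxy carbonate F2.
- Dess–Martin oxidation should give the 3-ketone F3.
- KOtBu in THF equilibrates the enolates, and only the C4 enolate can reach the carbonate, so C-acylation (5-exo-trig, loss of methanol) closes the lactone on the α face; the C2 enolate of the resulting 3-oxo lactone is trapped with PhNTf2 as the enol triflate F4.
- Reduction of the triflate with Pd(OAc)2, PPh3, Bu3N and HCO2H (zerovalent palladium, formate as hydride source) comes back to the route at 25.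

Step 8. The stabilised allyl radical may be reduced by the stannane before it adds to the fully substituted β-carbon, returning the isopropenyl compound. The fallback is a Lewis-acid-promoted intramolecular conjugate ene reaction and sets out from 9 (no chlorination) and 4:
- The step 6 conditions should give the hydroxy ester F5.
- Pyridinium chlorochromate as in step 7 should give the bis-enone F6.
- Me2AlCl in CH2Cl2 at −78 → 0 °C activates the ring enone; the isopropenyl terminus attacks C8 and a methyl hydrogen is transferred, since the bridgehead C13–H cannot be lost. This gives the same methylidene bicycle and comes back to the route at 13.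

Step 9. The triple enolisation may go astray at the γ-acyloxy enone of the chain (deprotonation at the allylic CH2–O, elimination of the carboxylate), and the facial selectivity at C6 may be modest. The fallback keeps the chain oxygen as a silyl ether until after the [3,3] shift and sets out from 4 and 10:
- Et3SiCl and imidazole should give the silyl ether F7.
- The step 6 conditions with 10 should give the adduct F8.
- Pyridinium chlorochromate (transposition only) should give the enone F9.
- Bu3SnH/AIBN should give the bicyclic ketone F10.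
- Ireland–Claisen rearrangement with only one ketone to protect should give the acid F11.
- Me2NCH(OtBu)2 should give the tert-butyl ester F12.
- HF·pyridine should give the alcohol F13, which is oxidised at once with Dess–Martin periodinane to come back to the route at 17.

Further compounds
F1 | step 16 | 10α-methyl carbonate of iodo ether 21 | IC[C@]14C[C@]23C[C@H]1C[C@H](O4)[C@H]2[C@]5(OC(=O)OC)CCC=C(C)[C@H]5[C@@H]3C(=O)OC(C)(C)C
F2 | step 16 | 3-hydroxy-3,4-dihydro derivative of F1 (mixture at C3 and C4) | IC[C@]14C[C@]23C[C@H]1C[C@H](O4)[C@H]2[C@]5(OC(=O)OC)CCC(O)C(C)[C@H]5[C@@H]3C(=O)OC(C)(C)C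
F3 | step 16 | 3-ketone of F2 (mixture at C4) | IC[C@]14C[C@]23C[C@H]1C[C@H](O4)[C@H]2[C@]5(OC(=O)OC)CCC(=O)C(C)[C@H]5[C@@H]3C(=O)OC(C)(C)C
F4 | step 16 | 3-trifloxy-Δ2 19,10-lactone (enol triflate of the 3-oxo lactone) | IC[C@]14C[C@]23C[C@H]1C[C@H](O4)[C@H]2[C@@]56CC=C(OS(=O)(=O)C(F)(F)F)[C@@](C)(C(=O)O5)[C@H]6[C@@H]3C(=O)OC(C)(C)C
F5 | step 8 | (E)-4-hydroxy-2-methylocta-2,7-dien-1-yl 2-[(5R)-1-hydroxy-5-(prop-1-en-2-yl)cyclohex-2-en-1-yl]acetate (mixture at both carbinol carbons) | CC(=C)[C@H]1CC(O)(CC(=O)OC/C(C)=C/C(O)CCC=C)C=CC1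
F6 | step 8 | (E)-2-methyl-4-oxoocta-2,7-dien-1-yl 2-[(5S)-3-oxo-5-(prop-1-en-2-yl)cyclohex-1-en-1-yl]acetate | CC(=C)[C@H]1CC(CC(=O)OC/C(C)=C/C(=O)CCC=C)=CC(=O)C1
F7 | step 9 | (E)-2-methyl-4-(triethylsilyloxy)octa-2,7-dien-1-yl acetate (racemic) | CC(=O)OC/C(C)=C/C(O[Si](CC)(CC)CC)CCC=C
F8 | step 9 | 1,2-adduct of F7 with 10 (mixture at both oxygenated carbons) | ClCC(=C)[C@H]1CC(O)(CC(=O)OC/C(C)=C/C(O[Si](CC)(CC)CC)CCC=C)C=CC1
F9 | step 9 | transposed ring enone from F8 (chain silyl ether retained) | ClCC(=C)[C@H]1CC(CC(=O)OC/C(C)=C/C(O[Si](CC)(CC)CC)CCC=C)=CC(=O)C1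
F10 | step 9 | (1R,5S)-6-methylidene-3-oxobicyclo[3.2.1]octan-1-yl acetic ester of the silylated chain | C=C1C[C@]2(CC(=O)OC/C(C)=C/C(O[Si](CC)(CC)CC)CCC=C)C[C@H]1CC(=O)C2
F11 | step 9 | Claisen acid with 4-(triethylsilyloxy) chain (mixture at gibberellane C5 and C10) | C=C1C[C@]2([C@@H](C(=O)O)C(C(C)=C)C(O[Si](CC)(CC)CC)CCC=C)C[C@H]1CC(=O)C2
F12 | step 9 | tert-butyl ester of F11 | C=C1C[C@]2([C@@H](C(=O)OC(C)(C)C)C(C(C)=C)C(O[Si](CC)(CC)CC)CCC=C)C[C@H]1CC(=O)C2
F13 | step 9 | 4-hydroxy tert-butyl ester from F12 | C=C1C[C@]2([C@@H](C(=O)OC(C)(C)C)C(C(C)=C)C(O)CCC=C)C[C@H]1CC(=O)C2
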